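**Plan**
1. Cα is the enol-ether carbon bearing O and ring B. Cβ is its partner bearing the prenylated ring A and the cyclobutane CH. The cuts are the tertiary O–Cα bond, then Cβ–ring A, then Cα–ring B, which leaves diaryl ether 30 and tricyclic δ-lactone 21.
2. Lactone 21 is cut at the carbinol C–CH3 bond and at the C=C of a cyclobutylidene acetate. This leads back to cis-6,6-dimethylbicyclo[3.2.0]hept-2-en-7-one 10.
3. Enabling feature: the gem-dimethylcyclobutane cis-fused to the cyclopentane. When the cyclobutane CH bonded to Cβ is written as C=O, the four-membered ring (C=O, allylic fusion CH, second fusion CH, CMe2), with an alkene beside the first fusion carbon, is the 1,3-acyl-shift isomer of 3,3-dimethylnorbornenone 9.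
4. Forward ring order: norbornene bicycle, cyclobutanone (step 5, cyclopentene carried over), δ-lactone, seven-membered oxepinone, dihydropyran. The two aryl rings arrive already joined through oxygen.
5. Stereochemistry: asymmetric hydrosilylation of norbornadiene fixes the bridgeheads. The bridgehead next to CMe2 becomes one fusion carbon and the tether in step 5 sets the other. Convex-face delivery of H2 (cyclobutane CH) and of methyl (carbinol carbon) sets the last two centres.

Key step: step 5

Remarks on the chemistry: exo means the convex face (the side of the fusion hydrogens) and endo the concave face, with bicyclo[3.2.0]heptane locants throughout. Compounds 32 and 33 are drawn as open hydroxy ketones although each may rest partly as its cyclic hemiketal. The sense of induction of (R)-MeO-MOP is taken from the exo-norbornanol series.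

**Step 1**
Reactants: 1 bicyclo[2.2.1]hepta-2,5-diene (norbornadiene)
Product: 2 (1R,4R,5S)-5-exo-(trichlorosilyl)bicyclo[2.2.1]hept-2-ene
Conditions: HSiCl3 (1.0 equiv), [PdCl(η3-C3H5)]2 (0.05 mol %), (R)-MeO-MOP (0.2 mol %), neat, 0 °C
Reagents that add atoms: trichlorosilane, Cl[SiH](Cl)Cl
Why: Palladium-catalysed asymmetric hydrosilylation adds H–Si syn to the exo face of one of the two equivalent alkenes, so the chiral monophosphine desymmetrises 1 and fixes both bridgeheads and the C–Si carbon, while one equivalent of silane spares the second alkene.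

**Step 2**
Reactants: 2 (1R,4R,5S)-5-exo-(trichlorosilyl)bicyclo[2.2.1]hept-2-ene
Product: 3 (1R,2S,4R)-bicyclo[2.2.1]hept-5-en-2-exo-ol
Conditions: KF, KHCO3, 30% H2O2, THF/MeOH, rt
Reagents that add atoms: hydrogen peroxide, OO
Why: Tamao–Fleming oxidation turns C–Si into C–OH with retention and leaves the alkene alone.

**Step 3**
Reactants: 3 (1R,2S,4R)-bicyclo[2.2.1]hept-5-en-2-exo-ol
Product: 4 (1R,4R)-bicyclo[2.2.1]hept-5-en-2-one
Conditions: Dess–Martin periodinane, CH2Cl2, 0 °C to rt
Reagents that add atoms: none
Why: Dess–Martin oxidation removes only the carbinol centre, and the bridgehead next to the carbonyl cannot enolise, so the configuration of the bicycle is safe.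

**Step 4**
Reactants: 4 (1R,4R)-bicyclo[2.2.1]hept-5-en-2-one; 5 iodomethane
Product: 9 (1R,4S)-3,3-dimethylbicyclo[2.2.1]hept-5-en-2-one, via parent lithium enolate 6 (not isolated), via 3-exo-methyl ketone 7 (not isolated), via methylated lithium enolate 8 (not isolated)
Conditions: LDA, THF, −78 °C, then MeI; second charge of LDA, −78 °C, then MeI, to 0 °C
Reagents that add atoms: iodomethane 5, CI
Why: Two kinetic enolate alkylations at C3, the only enolisable carbon, install the gem-dimethyl group without regiochemical ambiguity, and the transient exo-methyl centre disappears with the second methylation.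

**Step 5**
Reactants: 9 (1R,4S)-3,3-dimethylbicyclo[2.2.1]hept-5-en-2-one
Product: 10 (1R,5S)-6,6-dimethylbicyclo[3.2.0]hept-2-en-7-one (cis-fused)
Conditions: hν (300 nm lamps, Pyrex), degassed pentane (0.02 M), 15 °C, no sensitiser, stopped at partial conversion, 9 recovered and recycled
Reagents that add atoms: none
Why: Direct n→π* excitation of the β,γ-unsaturated ketone populates S1, in which the bond between the carbonyl carbon C2 and the allylic bridgehead C1 breaks to a tethered acyl/allyl radical pair, and the acyl carbon rebonds at the far allyl terminus C5 (photochemical 1,3-acyl shift of a bicyclo[2.2.1]hept-5-en-2-one, the known entry to bicyclo[3.2.0]hept-2-en-7-ones). The only ring closed is the cyclobutanone (C2, C3, C4, C5 of 9), formed by in-cage recombination of the acyl radical with an allyl terminus, while the old C1–C7–C4–C5–C6 ring lives on as the cyclopentene with its alkene moved to C6=C1. The one new stereocentre (C5 of 9, C1 of 10) is controlled by the C3–C4 tether: the acyl carbon hangs from C4 and can reach C5 only on the face it already occupies, so the fusion must be cis, and the untouched bridgehead C4 (C5 of 10) carries the absolute configuration over. The step needs the singlet shift to win over the triplet oxa-di-π-methane rearrangement, over cleavage of the C2–C3 bond with loss of CO, and over fragmentation to cyclopentadiene plus dimethylketene. Allylic stabilisation makes C1–C2 the weakest α-bond, the absence of any sensitiser or ketone or arene solvent keeps the triplet unpopulated, and partial conversion with recycling of 9 limits secondary photolysis of 10, which absorbs in the same window.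

**Step 6**
Reactants: 10 (1R,5S)-6,6-dimethylbicyclo[3.2.0]hept-2-en-7-one; 11 triethyl phosphonoacetate
Product: 12 ethyl (E)-2-[(1R,5S)-6,6-dimethylbicyclo[3.2.0]hept-2-en-7-ylidene]acetate
Conditions: (EtO)2P(O)CH2CO2Et, NaH, THF, 0 °C to reflux
Reagents that add atoms: triethyl phosphonoacetate 11, CCOC(=O)CP(=O)(OCC)OCC
Why: Horner–Wadsworth–Emmons olefination profits from the strain-activated cyclobutanone carbonyl despite the quaternary neighbour, the ester should point away from CMe2 (E), and either geometry converges in step 9.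

**Step 7**
Reactants: 12 ethyl (E)-2-[(1R,5S)-6,6-dimethylbicyclo[3.2.0]hept-2-en-7-ylidene]acetate
Product: 13 2,3-exo-epoxide of 12 (oxygen cis to the fusion hydrogens)
Conditions: mCPBA, CH2Cl2, 0 °C
Reagents that add atoms: 3-chloroperbenzoic acid, OOC(=O)c1cccc(Cl)c1
Why: Prilezhaev epoxidation picks the electron-rich cyclopentene over the enoate and attacks the convex face, and with the cyclobutanone already olefinated no Baeyer–Villiger path is open.

**Step 8**
Reactants: 13 2,3-exo-epoxide of 12
Product: 16 ethyl (E)-2-[2-exo-hydroxy-6,6-dimethylbicyclo[3.2.0]hept-3-en-7-ylidene]acetate, via hydroxy selenide 14 (not isolated), via selenoxide 15 (not isolated)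
Conditions: (PhSe)2, NaBH4, EtOH, rt to reflux; then THF, 30% H2O2, 0 °C to rt
Reagents that add atoms: none
Why: In this organoselenium epoxide-to-allylic-alcohol transposition the selenolate must arrive anti to oxygen from the concave face, where the line of attack on C2 runs into cyclobutane carbon C7 whereas that on C3 points outward, so oxygen stays on C2, and selenoxide syn-elimination toward the endo hydrogen of C4 gives the C3=C4 alkene (any elimination toward the carbinol gives the 2-ketone, which also ends in 18).

**Step 9**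
Reactants: 16 ethyl (E)-2-[2-exo-hydroxy-6,6-dimethylbicyclo[3.2.0]hept-3-en-7-ylidene]acetate
Product: 17 ethyl 2-[2-exo-hydroxy-6,6-dimethylbicyclo[3.2.0]heptan-7-endo-yl]acetate
Conditions: H2 (1 atm), Pd/C, EtOAc, rt
Reagents that add atoms: none
Why: Heterogeneous hydrogenation saturates both alkenes and delivers hydrogen to the cyclobutylidene from the convex face, so the new C7–H is exo and the acetate arm is endo, cis to the cyclopentane ring.

**Step 10**
Reactants: 17 ethyl 2-[2-exo-hydroxy-6,6-dimethylbicyclo[3.2.0]heptan-7-endo-yl]acetate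
Product: 18 ethyl 2-[6,6-dimethyl-2-oxobicyclo[3.2.0]heptan-7-endo-yl]acetate
Conditions: Dess–Martin periodinane, CH2Cl2, rt
Reagents that add atoms: none
Why: Dess–Martin oxidation of the secondary alcohol is neutral, touches no other group, and the cis ring fusion next to the new ketone cannot invert.

**Step 11**
Reactants: 18 ethyl 2-[6,6-dimethyl-2-oxobicyclo[3.2.0]heptan-7-endo-yl]acetate; 19 methyllithium
Product: 21 δ-lactone of 2-[2-endo-hydroxy-2-exo,6,6-trimethylbicyclo[3.2.0]heptan-7-endo-yl]acetic acid, via tertiary carbinol ester 20 (not isolated)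
Conditions: MeLi (1.1 equiv), CeCl3 (1.2 equiv), THF, −78 to 0 °C; aq. NH4Cl
Reagents that add atoms: methyllithium 19, [Li]C
Why: The weakly basic organocerium reagent adds 1,2 to the ketone in preference to the ester and from the convex face (the concave face also carries the ester arm), so methyl ends exo and the endo alkoxide closes the six-membered lactone by transesterification.

**Step 12**
Reactants: 22 4-chlororesorcinol
Product: 23 2-chloro-5-(methoxymethoxy)phenol
Conditions: MOMCl (1.0 equiv), iPr2NEt, CH2Cl2, 0 °C
Reagents that add atoms: chloromethyl methyl ether, COCCl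
Why: In this mono-O-alkylation the hydroxyl para to chlorine is the open and more nucleophilic one, while the hydroxyl flanked by chlorine stays free for the later ether coupling.

**Step 13**
Reactants: 23 2-chloro-5-(methoxymethoxy)phenol
Product: 24 2-chloro-4-iodo-5-(methoxymethoxy)phenol
Conditions: NIS, MeCN, 0 °C to rt
Reagents that add atoms: N-iodosuccinimide, O=C1CCC(=O)N1I
Why: Electrophilic aromatic iodination goes para to the free hydroxyl and ortho to OMOM, because the only other activated position lies crowded between the two oxygens.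

**Step 14**
Reactants: 24 2-chloro-4-iodo-5-(methoxymethoxy)phenol; 25 tributyl(3-methylbut-2-en-1-yl)stannane
Product: 26 2-chloro-5-(methoxymethoxy)-4-(3-methylbut-2-en-1-yl)phenol
Conditions: Pd(PPh3)4 (5 mol %), DMF, 90 °C
Reagents that add atoms: tributyl(3-methylbut-2-en-1-yl)stannane 25, CCCC[Sn](CCCC)(CCCC)CC=C(C)C
Why: Stille coupling engages only the C–I bond, tolerates the free phenol and the chloride, and transfers the prenyl group through its unsubstituted terminus.

**Step 15**
Reactants: 27 3-iodophenol
Product: 28 1-iodo-3-(methoxymethoxy)benzene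
Conditions: MOMCl, iPr2NEt, CH2Cl2, 0 °C to rt
Reagents that add atoms: chloromethyl methyl ether, COCCl
Why: Standard MOM protection gives an ether that survives copper, lithium and palladium chemistry and steers the next halogenation.

**Step 16**
Reactants: 28 1-iodo-3-(methoxymethoxy)benzene
Product: 29 1-bromo-2-iodo-4-(methoxymethoxy)benzene
Conditions: NBS, MeCN, 0 °C to rt
Reagents that add atoms: N-bromosuccinimide, O=C1CCC(=O)N1Br
Why: NBS in acetonitrile brominates aryl ethers para to the alkoxy group, which here is the carbon next to iodine.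

**Step 17**
Reactants: 26 2-chloro-5-(methoxymethoxy)-4-(3-methylbut-2-en-1-yl)phenol; 29 1-bromo-2-iodo-4-(methoxymethoxy)benzene
Product: 30 1-bromo-2-[2-chloro-5-(methoxymethoxy)-4-(3-methylbut-2-en-1-yl)phenoxy]-4-(methoxymethoxy)benzene
Conditions: CuI (10 mol %), picolinic acid (20 mol %), K3PO4, DMSO, 90 °C
Reagents that add atoms: none
Why: The ligand-accelerated Ullmann ether synthesis couples hindered phenols with ortho-substituted aryl iodides, and at this temperature C–I reacts well ahead of C–Br and C–Cl.

**Step 18**
Reactants: 30 diaryl ether; 21 tricyclic δ-lactone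
Product: 32 1-{2-[2-chloro-5-(methoxymethoxy)-4-prenylphenoxy]-4-(methoxymethoxy)phenyl}-2-[2-endo-hydroxy-2-exo,6,6-trimethylbicyclo[3.2.0]heptan-7-endo-yl]ethan-1-one, via aryllithium 31 (not isolated)
Conditions: n-BuLi (1.0 equiv), THF, −78 °C; then 21, −78 °C; aq. NH4Cl
Reagents that add atoms: none
Why: Bromine–lithium exchange is fast while the aryl chloride cannot exchange, so the two rings do not scramble, and addition of an aryllithium to a δ-lactone stops at the hemiketal alkoxide at low temperature, as in C-aryl glycoside synthesis.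

**Step 19**
Reactants: 32 hydroxy ketone
Product: 33 11-[2-endo-hydroxy-2-exo,6,6-trimethylbicyclo[3.2.0]heptan-7-endo-yl]-3,7-bis(methoxymethoxy)-2-prenyldibenzo[b,f]oxepin-10(11H)-one (C11 epimers)
Conditions: Pd2(dba)3 (5 mol %), XPhos (12 mol %), NaOtBu (2.5 equiv), toluene, 90 °C
Reagents that add atoms: none
Why: Intramolecular Buchwald–Hartwig-type α-arylation of the aryl alkyl ketone enolate with the tethered aryl chloride closes the seven-membered ring at Cβ, and the configuration of the new centre is irrelevant because it becomes sp2 in step 20.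

**Step 20**
Reactants: 33 dibenzoxepinone
Product: 34 bis(methoxymethyl) ether of the target
Conditions: PPTS (20 mol %), 4 Å MS, toluene, 80 °C
Reagents that add atoms: none
Why: In this acid-catalysed hemiketalisation and dehydration the endo tertiary hydroxyl adds to the ketone in a six-membered mode, the oxocarbenium ion stabilised by the para-alkoxyaryl group loses the acidic Cβ–H, and such mild acid leaves the tertiary C–O bond, the MOM ethers and the prenyl group alone.

**Step 21**
Reactants: 34 bis(methoxymethyl) ether of the target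
Product: 36 CNP0185814.1, via bis(trimethylsilyl) ether 35 (not isolated)
Conditions: TMSOTf, 2,2'-bipyridyl, MeCN, 0 °C to rt; then H2O, rt
Reagents that add atoms: none
Why: The silyl triflate and bipyridyl cleavage of aromatic MOM ethers runs through the aryl silyl ethers in a buffered medium without free protic acid, which protects the enol ether from hydrolysis and the ortho-prenylphenol from chroman formation.

**Compound list**
1 | bicyclo[2.2.1]hepta-2,5-diene | C1=CC2C=CC1C2 | starting material
2 | (1R,4R,5S)-5-exo-(trichlorosilyl)bicyclo[2.2.1]hept-2-ene | Cl[Si](Cl)(Cl)[C@H]1C[C@H]2C[C@@H]1C=C2 | intermediate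
3 | (1R,2S,4R)-bicyclo[2.2.1]hept-5-en-2-exo-ol | O[C@H]1C[C@H]2C[C@@H]1C=C2 | intermediate
4 | (1R,4R)-bicyclo[2.2.1]hept-5-en-2-one | O=C1C[C@H]2C[C@@H]1C=C2 | intermediate
5 | iodomethane | CI | starting material
6 | lithium enolate of 4 | [Li]OC1=C[C@H]2C[C@@H]1C=C2 | intermediate
7 | (1R,3S,4S)-3-exo-methylbicyclo[2.2.1]hept-5-en-2-one | O=C1[C@@H](C)[C@H]2C[C@@H]1C=C2 | intermediate
8 | lithium enolate of 7 | [Li]OC1=C(C)[C@H]2C[C@@H]1C=C2 | intermediate
9 | (1R,4S)-3,3-dimethylbicyclo[2.2.1]hept-5-en-2-one | O=C1C(C)(C)[C@H]2C[C@@H]1C=C2 | intermediate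
10 | (1R,5S)-6,6-dimethylbicyclo[3.2.0]hept-2-en-7-one | O=C1[C@H]2[C@H](CC=C2)C1(C)C | intermediate
11 | triethyl phosphonoacetate | CCOC(=O)CP(=O)(OCC)OCC | starting material
12 | ethyl (E)-2-[(1R,5S)-6,6-dimethylbicyclo[3.2.0]hept-2-en-7-ylidene]acetate | CCOC(=O)/C=C1\[C@H]2[C@H](CC=C2)C1(C)C | intermediate
13 | 2,3-exo-epoxide of 12 | CCOC(=O)/C=C1\[C@@H]2[C@H]3O[C@H]3C[C@@H]2C1(C)C | intermediate
14 | 2-exo-hydroxy-3-endo-(phenylselanyl) ester | CCOC(=O)/C=C1\[C@@H]2[C@@H](O)[C@H]([Se]c3ccccc3)C[C@@H]2C1(C)C | intermediate
15 | selenoxide of 14 | CCOC(=O)/C=C1\[C@@H]2[C@@H](O)[C@H]([Se](=O)c3ccccc3)C[C@@H]2C1(C)C | intermediate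
16 | ethyl (E)-2-[2-exo-hydroxy-6,6-dimethylbicyclo[3.2.0]hept-3-en-7-ylidene]acetate | CCOC(=O)/C=C1\[C@H]2[C@H](C=C[C@@H]2O)C1(C)C | intermediate
17 | ethyl 2-[2-exo-hydroxy-6,6-dimethylbicyclo[3.2.0]heptan-7-endo-yl]acetate | CCOC(=O)C[C@@H]1[C@H]2[C@H](CC[C@@H]2O)C1(C)C | intermediate
18 | ethyl 2-[6,6-dimethyl-2-oxobicyclo[3.2.0]heptan-7-endo-yl]acetate | CCOC(=O)C[C@@H]1[C@H]2[C@H](CCC2=O)C1(C)C | intermediate
19 | methyllithium | [Li]C | starting material
20 | ethyl 2-[2-endo-hydroxy-2-exo,6,6-trimethylbicyclo[3.2.0]heptan-7-endo-yl]acetate (formed as its alkoxide) | CCOC(=O)C[C@@H]1[C@H]2[C@H](CC[C@@]2(C)O)C1(C)C | intermediate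
21 | tricyclic δ-lactone | O=C1C[C@@H]2[C@H]3[C@H](CC[C@@]3(C)O1)C2(C)C | intermediate
22 | 4-chlororesorcinol | Oc1ccc(Cl)c(O)c1 | starting material
23 | 2-chloro-5-(methoxymethoxy)phenol | COCOc1ccc(Cl)c(O)c1 | intermediate
24 | 2-chloro-4-iodo-5-(methoxymethoxy)phenol | COCOc1cc(O)c(Cl)cc1I | intermediate
25 | tributyl(3-methylbut-2-en-1-yl)stannane | CCCC[Sn](CCCC)(CCCC)CC=C(C)C | starting material
26 | 2-chloro-5-(methoxymethoxy)-4-(3-methylbut-2-en-1-yl)phenol | CC(C)=CCc1cc(Cl)c(O)cc1OCOC | intermediate
27 | 3-iodophenol | Oc1cccc(I)c1 | starting material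
28 | 1-iodo-3-(methoxymethoxy)benzene | COCOc1cccc(I)c1 | intermediate
29 | 1-bromo-2-iodo-4-(methoxymethoxy)benzene | COCOc1ccc(Br)c(I)c1 | intermediate
30 | diaryl ether (ring A chloride, ring B bromide) | CC(C)=CCc1cc(Cl)c(Oc2cc(OCOC)ccc2Br)cc1OCOC | intermediate
31 | ring B aryllithium from 30 | [Li]c1ccc(OCOC)cc1Oc1cc(OCOC)c(CC=C(C)C)cc1Cl | intermediate
32 | hydroxy ketone | CC(C)=CCc1cc(Cl)c(Oc2cc(OCOC)ccc2C(=O)C[C@@H]2[C@H]3[C@H](CC[C@@]3(C)O)C2(C)C)cc1OCOC | intermediate
33 | dibenzo[b,f]oxepin-10(11H)-one, C11 epimers | CC(C)=CCc1cc2c(cc1OCOC)Oc1cc(OCOC)ccc1C(=O)C2[C@@H]1[C@H]2[C@H](CC[C@@]2(C)O)C1(C)C | intermediate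
34 | bis(methoxymethyl) ether of the target | CC(C)=CCc1cc2c(cc1OCOC)Oc1cc(OCOC)ccc1C1=C2[C@@H]2[C@H]3[C@H](CC[C@@]3(C)O1)C2(C)C | intermediate
35 | bis(trimethylsilyl) ether of the target | CC(C)=CCc1cc2c(cc1O[Si](C)(C)C)Oc1cc(O[Si](C)(C)C)ccc1C1=C2[C@@H]2[C@H]3[C@H](CC[C@@]3(C)O1)C2(C)C | intermediate
36 | CNP0185814.1 | CC(C)=CCc1cc2c(cc1O)Oc1cc(O)ccc1C1=C2[C@@H]2[C@H]3[C@H](CC[C@@]3(C)O1)C2(C)C | target

**Totals**
Total step count: 21. Longest linear sequence: 15 (steps 1–11 and 18–21). Steps 12–17 build the diaryl ether in parallel.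

**Steps most likely to fail**

Step 19. Oxidative addition into the electron-rich, ortho-substituted aryl chloride may be slow. The crowded palladium enolate may also undergo β-hydride elimination or protodehalogenation instead of closing the seven-membered ring. The fallback sets out from 32 and forms the C–C bond from an alkenyl boronate instead of an enolate. PPTS in toluene first dehydrates 32 to the 6-aryl-3,4-dihydro-2H-pyran F1. One equivalent of Br2 in CH2Cl2 at −78 °C followed by Et3N then places bromine on the enol-ether β-carbon, which is far more nucleophilic than the prenyl alkene, and gives the bromo enol ether F2. Pd2(dba)3/XPhos, B2pin2 and K3PO4 in aqueous dioxane convert the C–Br bond into the alkenyl boronate F3. This closes onto the aryl chloride in the same flask by intramolecular Suzuki–Miyaura coupling. The route is rejoined at 34.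

Step 8. The concave-face opening of the epoxide may show poor site selectivity, or it may stall under the endo methyl group. The fallback sets out from 12 and fixes the oxygen position by a carbonyl transposition instead of by the site of nucleophilic attack. CrO3·3,5-dimethylpyrazole oxidises the only allylic methylene (C4) to the cyclopentenone F4. Weitz–Scheffer epoxidation (tBuOOH, DBU) on the convex face gives the epoxy ketone F5. Wharton transposition (N2H4·H2O, AcOH, MeOH) then moves the alkene to C3=C4 and leaves the exo hydroxyl on C2. The route is rejoined at 16.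

Step 5. Cleavage on the quaternary side of the carbonyl, fragmentation to diene plus ketene, and secondary photolysis of the product may erode the material balance. The fallback keeps the same acyl shift but changes the order of events and sets out from 4. The parent ketone, which has no quaternary α-carbon to compete with the allylic bond, is irradiated under the same sensitiser-free conditions to (1S,5R)-bicyclo[3.2.0]hept-2-en-7-one F6. Two LDA/MeI alkylations at C6 follow, passing through the 6-exo-methyl ketone F7. The other α-carbon is the fusion CH, and its enolate would put a double bond at the junction of the strained bicycle. The route is rejoined at 10.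

**Further compounds**
F1 | step 19 | 6-aryl-3,4-dihydro-2H-pyran from dehydration of 32 | CC(C)=CCc1cc(Cl)c(Oc2cc(OCOC)ccc2C2=C[C@@H]3[C@H]4[C@H](CC[C@@]4(C)O2)C3(C)C)cc1OCOC
F2 | step 19 | bromo enol ether (Br on Cβ) | CC(C)=CCc1cc(Cl)c(Oc2cc(OCOC)ccc2C2=C(Br)[C@@H]3[C@H]4[C@H](CC[C@@]4(C)O2)C3(C)C)cc1OCOC
F3 | step 19 | alkenyl pinacol boronate (B on Cβ) | CC(C)=CCc1cc(Cl)c(Oc2cc(OCOC)ccc2C2=C(B5OC(C)(C)C(C)(C)O5)[C@@H]3[C@H]4[C@H](CC[C@@]4(C)O2)C3(C)C)cc1OCOC
F4 | step 8 | ethyl (E)-2-[6,6-dimethyl-4-oxobicyclo[3.2.0]hept-2-en-7-ylidene]acetate | CCOC(=O)/C=C1\[C@H]2[C@H](C(=O)C=C2)C1(C)C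
F5 | step 8 | 2,3-exo-epoxy-4-oxo ester | CCOC(=O)/C=C1\[C@@H]2[C@H]3O[C@H]3C(=O)[C@@H]2C1(C)C
F6 | step 5 | (1S,5R)-bicyclo[3.2.0]hept-2-en-7-one | O=C1[C@H]2[C@H](CC=C2)C1
F7 | step 5 | 6-exo-methylbicyclo[3.2.0]hept-2-en-7-one | O=C1[C@H]2[C@H](CC=C2)[C@H]1C
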